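At 72.0 h the midnight flask reads 12% product and the dusk flask reads 6%, about half as much, though both read 17% at 6.00 h. The two differ in temperature, 5 °C against 11 °C.

| flask | substrate | reagent in the second phase | temperature | remark | time | volume of the second phase over the first |
|---|---|---|---|---|---|---|
| midnight | 0.020 M | 0.022 M | 5 °C | the very flask that is asked about, followed so far |  |  |
| dusk | 0.020 M | 0.022 M | 11 °C | run made earlier |  |  |
| flask | 0.020 M | 0.0220 M | 5 °C |  | 3.0 d | 0.25 |

| run | time / h | product / % | substrate / % |
|---|---|---|---|
| midnight | 6.00 | 17 | 85 |
| midnight | 20.0 | 22 | 73 |
| midnight | 30.0 | 25 | 78 |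
| midnight | 48.0 | 17 | 80 |
| midnight | 72.0 | 12 | 85 |
| dusk | 6.00 | 17 | 82 |
| dusk | 20.0 | 19 | 76 |
| dusk | 30.0 | 15 | 83 |
| dusk | 48.0 | 10 | 85 |
| dusk | 72.0 | 6 | 91 |

(each reading ± 2 percentage points)

- in the second phase: reagent in the second phase; everything else is in the first
- charges count per volume of the first phase; a concentration in a rate is the amount of a species over the volume of its own phase; every rate counts per litre of the first phase
- what is taken out of product is counted as made
- the analysis behind the earlier runs scatters by 2 percentage points, standard deviation
- the earlier runs hold the two phases in the same ratio of volumes as the flask asked about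
- additions bring no volume worth counting

- Thursday's: change nothing and wait 6.0 d more
- Sunday's: at 3.0 d add substrate, 50.0% of the amount charged, then wait 6.0 d
- Monday's: at 3.0 d take out 90% of the product then present, then wait 6.0 d
- Tuesday's: at 3.0 d raise the temperature by 10 K, then wait 6.0 d

* product, in percent of the substrate first charged, at 3.0 d
* the option that brings most further product ("none" if no option brings more than 2 percentage points) (Thursday's / Sunday's / Monday's / Tuesday's / none)
* product present, with what was taken out counted in, in percent of the substrate first charged, after Thursday's
* product present, with what was taken out counted in, in percent of the substrate first charged, after Tuesday's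

In the midnight flask, substrate and product sum to 97.0% at 72.0 h, so falling product is returning to substrate. Dividing the rate of loss of product by the product present removes the amount and leaves one number per run, λ, read from the last two readings:

λ(midnight) = ln(17% / 12%) / 24.0 h = 0.0145 h⁻¹

λ(dusk) = ln(10% / 6%) / 24.0 h = 0.0213 h⁻¹

This fall constant, a pseudo-first-order constant, is a reading, and each point carries a scatter of 2 percentage points. The dusk flask ends lower because it reads lower at the start of that stretch, 10% against 17%, and because its λ is larger, by a factor of 1.47.

This reckoning takes the reading of 12% at 3.0 d as the product now, and the midnight λ carries it to 1.48% after Thursday's. Sunday's, scaled in proportion to the substrate, is reckoned at 2.23%. Monday's banks 90% of the product and, taking the end level as Thursday's, is reckoned to gain 0.28 points, less than the 2 points required. Tuesday's lifts the flask by 10 K from 5 °C, past dusk's 11 °C, and the dusk λ applied to it gives 0.560%. The choice of this reckoning is none.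

The forecast, resting on “a reagent that dies away on its own”, gives 12.5% now, 1.8% after Thursday's, 0.3% after Tuesday's, and none as best. Its Thursday figure stands above this reckoning's.

The flask gives 14.7% now, 3.15% after Thursday's, 0.0454% after Tuesday's, and none as best.

    reagent in the reaction phase ⇌ reagent in the second phase, rate k1*([reagent in the reaction phase] - [reagent in the second phase]/K1) per volume of the first phase (partition coefficient = 0.890, kL = 7.30 × 10⁻⁶ s⁻¹)
    substrate + reagent in the reaction phase ⇌ product (K = 29.0 M⁻¹, k = 0.0490 M⁻¹ s⁻¹, Ea = 42.0 kJ mol⁻¹, ΔH = 6.00 kJ mol⁻¹)
    reagent in the reaction phase → decomposed reagent (k = 5.60 × 10⁻⁶ s⁻¹, Ea = 92.0 kJ mol⁻¹)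
    (constants at 5 °C)

Monday's gain of 0.56 points is the highest of the options, and it stays under the 2 points margin. The same division on this flask, from 14.7% at 3.0 d to 3.15% after Thursday's, gives λ = 0.0107 h⁻¹ over that later stretch. The neighbour is the same flask read at 8.0 d. Carrying 14.7% forward with that λ gives 4.07% for it. The neighbour holds 4.09% product beside 95.9% substrate.

Readings and results are calculated with constants of no real substance; scatter was added.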